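**One-step world.** Take a world of one step: L binds G, at balance, and nothing else happens. Bound L over free L is then the binding constant, 340 M⁻¹, times dissolved G, whatever the amount of L. Our flask has more steps, and X makes its G, but that ratio still stands.

X 0.020 M (fed, over 2.0 d); L 0.0300 M; time 10 d; the fed solution adds 0.20 times the starting volume

    X + L ⇌ G + J (K1 = 1.0, k1 = 3.6 × 10⁻⁴ M⁻¹ s⁻¹)
    L + G ⇌ L.G, settled at all times (K2 = 340 M⁻¹)
    Q ⇌ G, rate k3*(cs3 - [G]) while solid is left; crystals form when [G] > cs3 (cs3 = 0.30 mM, k3 = 6.3 × 10⁻⁵ s⁻¹)
    L + J → L.J (k4 = 1.2 × 10⁻⁴ M⁻¹ s⁻¹)

- what is said of G includes Q
- amounts are per litre of the starting volume; all of the dose is in the solution fed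
- Q is a solid; its amount is given per volume of the solution
- run time (flask): 10 d

* part of the X that has reacted at 10 d
* share of the unused L that is free and not bound as L.G, at 10 d

**Turned round.** For bound L to outweigh free L, that product must pass one. This needs dissolved G of 2.94 mM, ten times the solubility. Can the flask get there? The X charged stands far above the solubility, so crystals should form. They exchange with a half-life of 3.06 h, far shorter than the run. While crystals last, dissolved G should stand above solubility by its net production over the dissolution coefficient, 6.3 × 10⁻⁵ s⁻¹. Were G made as fast as X is fed, our estimate puts it at 2.14 mM, still short of that need, and it should sink toward solubility as production fades.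

**Our reckoning.** With G exactly at solubility, the free share of unused L is one over one plus binding constant times solubility: 90.7 %. We call this the free-share ceiling, because G running above solubility can push the share down but not up. Free L should be the resting state of unused L. We commit to a little under the ceiling, and our hand gives no figure for c.

**The forecast.** It puts c at 86 %, between 82 % and 90 %, and the free share at 89.4 %, between 87.5 % and 90.5 %. It holds that “Crystals remain throughout”. Its free share lies 1.3 percentage points under our ceiling.

**The result.** The flask gives 86.8 % for c and 89.3 % for the free share, 1.4 points under the ceiling. By 2.00 d, the end of the feed, the first step had 46 % of its turnover behind it and crystallisation 12 %, with dissolved G at 8.84 × 10⁻⁴ M. Crystals then grew to 0.0136 M by 10.0 d, while dissolved G fell to 3.51 × 10⁻⁴ M. The neighbour flask with 0.018 M of L ended at 89.7 % free and the one with 0.051 M at 89.6 %, both under the same ceiling, though their free L stood at 9.38 % and 30.2 % of charge.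

All constants were drawn at random within sensible limits, and the outcome is calculated.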